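**Retrosynthetic overview**
- The target is an achiral 2-methoxy-6-alkyl-1,4-benzoquinone. The quinone is unveiled last by para-oxidation of a 3-methoxy-5-alkylphenol, itself obtained from a 3,5-dimethoxyphenyl precursor by mono-O-demethylation.
- Key disconnection: the C3–C4 bond of the pentadecanoic acid chain. A propanoate homoenolate (β-zincio ester, d3 synthon) is coupled with a primary alkyl bromide in an alkyl–alkyl Negishi reaction. Both carbons are natively electrophilic (acrylate β-carbon and C–Br carbon), and the acid oxidation level is delivered directly.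
- The C12 bromide comes from 3,5-dimethoxyphenyl Grignard and 1,12-dibromododecane (copper-catalysed aryl–alkyl coupling).
- No ring is formed. The only ring is the purchased benzene ring, oxidised to the quinone in the final step.

Assumption: the target has no stereocentre and no stereogenic alkene, so it is achiral and "single enantiomer" means the one constitution drawn.

**Route**

Step 1
Reactants: 1 1-bromo-3,5-dimethoxybenzene; 2 1,12-dibromododecane
Product: 4 1-(12-bromododecyl)-3,5-dimethoxybenzene, via 3,5-dimethoxyphenylmagnesium bromide 3 (not isolated)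
Conditions: 1, Mg, THF, reflux; then added slowly to 2 (3 equiv), Li2CuCl4 (3 mol%), THF/NMP, 0 °C to rt
Reagents that add atoms: none
Why: Kochi-type copper-catalysed Grignard–alkyl bromide coupling, in which the aryl cuprate formed in the flask displaces one primary bromide, while the threefold excess of 2 and inverse addition keep double arylation low.

Step 2
Reactants: 4 1-(12-bromododecyl)-3,5-dimethoxybenzene; 5 ethyl 3-bromopropanoate
Product: 7 ethyl 15-(3,5-dimethoxyphenyl)pentadecanoate, via 3-ethoxy-3-oxopropylzinc bromide 6 (not isolated)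
Conditions: 5 (1.6 equiv), Zn dust, LiCl, THF, 50 °C; then 4, Pd2(dba)3 (2 mol%), tricyclopentylphosphine (PCyp3, 8 mol%), N-methylimidazole (1.2 equiv), THF/NMP 2:1, 80 °C, 14 h
Reagents that add atoms: none
Why: Alkyl–alkyl Negishi cross-coupling of a zinc homoenolate, in which 4 adds oxidatively to zerovalent palladium bearing the bulky, electron-rich PCyp3, the β-zincio ester 6 (activated by N-methylimidazole) transmetalates and reductive elimination outruns β-hydride elimination, so the ester β-carbon and the C–Br carbon, both natively electrophilic, are joined with no stereocentre involved.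

Step 3
Reactants: 7 ethyl 15-(3,5-dimethoxyphenyl)pentadecanoate
Product: 9 15-(3-hydroxy-5-methoxyphenyl)pentadecanoic acid, via ethyl 15-(3-hydroxy-5-methoxyphenyl)pentadecanoate 8 (not isolated)
Conditions: EtSNa (4 equiv), DMF, 140 °C, 3 h; then 2 M aq NaOH, 60 °C, 1 h; then aq HCl to pH 2
Reagents that add atoms: sodium hydroxide, [Na+].[OH-] (its oxygen becomes the carboxylic OH)
Why: Thiolate SN2 O-demethylation stops after one methyl group because the phenoxide formed deactivates the ring towards loss of the second, and the hydroxide stage is a plain ester saponification in the same pot.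

Step 4
Reactants: 9 15-(3-hydroxy-5-methoxyphenyl)pentadecanoic acid
Product: 10 15-(5-methoxy-3,6-dioxocyclohexa-1,4-dien-1-yl)pentadecanoic acid
Conditions: Fremy's salt (KO3S)2NO (2.5 equiv), KH2PO4 buffer (pH 6), acetone/H2O, 0 °C to rt, 2 h
Reagents that add atoms: potassium nitrosodisulfonate (Fremy's salt), [K+].[K+].[O-]S(=O)(=O)N([O])S(=O)(=O)[O-]
Why: Teuber oxidation, in which one nitrosodisulfonate radical abstracts the phenolic hydrogen and a second adds through oxygen at the free para carbon (between the methoxy group and the chain), and loss of imidodisulfonate gives the 1,4-quinone whose carbonyl is flanked by OMe and the alkyl chain, with the carboxylic acid untouched at pH 6.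

**Compound list**

1 | 1-bromo-3,5-dimethoxybenzene | COc1cc(Br)cc(OC)c1 | starting material
2 | 1,12-dibromododecane | BrCCCCCCCCCCCCBr | starting material
3 | 3,5-dimethoxyphenylmagnesium bromide | COc1cc([Mg]Br)cc(OC)c1 | intermediate (not isolated)
4 | 1-(12-bromododecyl)-3,5-dimethoxybenzene | COc1cc(CCCCCCCCCCCCBr)cc(OC)c1 | intermediate
5 | ethyl 3-bromopropanoate | CCOC(=O)CCBr | starting material
6 | 3-ethoxy-3-oxopropylzinc bromide | CCOC(=O)CC[Zn]Br | intermediate (not isolated)
7 | ethyl 15-(3,5-dimethoxyphenyl)pentadecanoate | CCOC(=O)CCCCCCCCCCCCCCc1cc(OC)cc(OC)c1 | intermediate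
8 | ethyl 15-(3-hydroxy-5-methoxyphenyl)pentadecanoate (sodium phenoxide in the flask) | CCOC(=O)CCCCCCCCCCCCCCc1cc(O)cc(OC)c1 | intermediate (not isolated)
9 | 15-(3-hydroxy-5-methoxyphenyl)pentadecanoic acid | OC(=O)CCCCCCCCCCCCCCc1cc(O)cc(OC)c1 | intermediate
10 | 15-(5-methoxy-3,6-dioxocyclohexa-1,4-dien-1-yl)pentadecanoic acid | COC1=CC(=O)C=C(CCCCCCCCCCCCCCC(=O)O)C1=O | target

**Summary**

Total step count: 4. Longest linear sequence: 4 steps (1 → 4 → 7 → 9 → 10).

**Steps most likely to fail, with fallbacks**

Step 2 (homoenolate alkyl–alkyl coupling). The chelated β-zincio ester may transmetalate slowly, and the alkylpalladium may give the terminal alkene by β-hydride elimination. The fallback sets out from 4 and comes back at 9, using a propanal homoenolate equivalent at the aldehyde oxidation level. Bromide 4 is coupled with commercial 2-(1,3-dioxolan-2-yl)ethylmagnesium bromide (Li2CuCl4 3 mol%, THF, 0 °C to rt) to give 2-[14-(3,5-dimethoxyphenyl)tetradecyl]-1,3-dioxolane F1. Acetal hydrolysis (2 M HCl, THF, 40 °C) gives 15-(3,5-dimethoxyphenyl)pentadecanal F2. Pinnick oxidation (NaClO2, NaH2PO4, 2-methyl-2-butene, t-BuOH/H2O) gives 15-(3,5-dimethoxyphenyl)pentadecanoic acid F3. Mono-demethylation (EtSNa, DMF, 140 °C) then gives 9.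

Step 4 (Teuber oxidation). The para position is flanked by two substituents, and the soap-like substrate may oxidise sluggishly or partly at an ortho position. The fallback sets out from 9 and comes back at 10 by installing the para oxygen by a polar route. Elbs persulfate oxidation of the water-soluble disodium salt of 9 (K2S2O8, 2 M aq NaOH, 0 °C to rt) gives 15-[5-hydroxy-3-methoxy-2-(sulfooxy)phenyl]pentadecanoic acid F4. This is hydrolysed without isolation (aq HCl, 80 °C) to the hydroquinone 15-(2,5-dihydroxy-3-methoxyphenyl)pentadecanoic acid F5. Oxidation with FeCl3 in aqueous methanol at rt then gives 10.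

Step 1 (mono-arylation of the dibromide). Double arylation and biaryl homocoupling can erode the yield. The fallback sets out from 1 and comes back at 4 by reversing the roles of the partners. Commercial 12-bromo-1-dodecene is hydroborated with 9-borabicyclo[3.3.1]nonane (THF, rt) to 9-(12-bromododecyl)-9-borabicyclo[3.3.1]nonane F6. This is coupled with 1 in a B-alkyl Suzuki–Miyaura reaction (PdCl2(dppf) 3 mol%, K3PO4, THF/DMF, 50 °C), conditions under which the primary C–Br bond is not touched, to give 4.

**Further compounds**

F1 | step 2 | 2-[14-(3,5-dimethoxyphenyl)tetradecyl]-1,3-dioxolane | COc1cc(OC)cc(CCCCCCCCCCCCCCC2OCCO2)c1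
F2 | step 2 | 15-(3,5-dimethoxyphenyl)pentadecanal | COc1cc(OC)cc(CCCCCCCCCCCCCCC=O)c1
F3 | step 2 | 15-(3,5-dimethoxyphenyl)pentadecanoic acid | COc1cc(OC)cc(CCCCCCCCCCCCCCC(=O)O)c1
F4 | step 4 | 15-[5-hydroxy-3-methoxy-2-(sulfooxy)phenyl]pentadecanoic acid | COc1cc(O)cc(CCCCCCCCCCCCCCC(=O)O)c1OS(=O)(=O)O
F5 | step 4 | 15-(2,5-dihydroxy-3-methoxyphenyl)pentadecanoic acid | COc1cc(O)cc(CCCCCCCCCCCCCCC(=O)O)c1O
F6 | step 1 | 9-(12-bromododecyl)-9-borabicyclo[3.3.1]nonane | BrCCCCCCCCCCCCB1C2CCCC1CCC2
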